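**Strategy.** Ring A is cut at C7–C8 and C5–C6. Its O7–C7–C6 unit, the C6 side chain and the tertiary oxygen are the atoms of 6,6-dimethyl-δ-valerolactone; C4a, C8a, C8 and C5 come from a 2-methyl-4-pyranone-3-carboxylate that already holds ring C and the chromene B ring. One operation, lateral acylation of the pyranone methyl group by the lactone and Claisen closure onto the ester, builds ring A with both phenols, the chain locked between them and the tertiary alcohol free. The precursor is ethyl 5-aryl-2-methyl-4-oxo-4H-pyran-3-carboxylate, made by Suzuki coupling; its 2′-oxygen is a TIPS ether, so fluoride, not acid, ends the route.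

Key step: step 9

Remark: the target has no stereocentre and no hindered axis (rotation about C3–C1′ is free), so it is achiral and needs no enantiocontrol; the ester alkyl group (ethyl, lost as ethanol) and the O2′ protecting group (TIPS) are spectators chosen freely.

**Route**

Step 1
Reactants: 1 4-bromobenzene-1,3-diol (4-bromoresorcinol); 2 3-methylbut-2-enoic acid
Product: 4 6-bromo-7-hydroxy-2,2-dimethylchroman-4-one, via aryl enone 3 (not isolated)
Conditions: P2O5–MeSO3H (solvent), 70 °C
Reagents that add atoms: none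
Why: Friedel–Crafts acylation should go to C6 of 1, the only position ortho/para to both hydroxyls that is not flanked by two substituents, and the ortho phenol then closes the ring by oxa-Michael addition (the standard chromanone synthesis from resorcinols), which places bromine at C6 and the free phenol at C7 by construction.

Step 2
Reactants: 4 6-bromo-7-hydroxy-2,2-dimethylchroman-4-one
Product: 5 6-bromo-2,2-dimethyl-7-(triisopropylsilyloxy)chroman-4-one
Conditions: TIPSCl, imidazole, DMF, rt
Reagents that add atoms: triisopropylsilyl chloride, CC(C)[Si](Cl)(C(C)C)C(C)C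
Why: Standard phenol silylation; a silyl ether is used at this oxygen because an acid-labile group would later expose the tertiary alcohol next to O5/O7 to cyclodehydration on removal, whereas TIPS tolerates hydride, Pd/base and amide base and leaves with fluoride.

Step 3
Reactants: 5 6-bromo-2,2-dimethyl-7-(triisopropylsilyloxy)chroman-4-one
Product: 7 6-bromo-2,2-dimethyl-7-(triisopropylsilyloxy)-2H-chromene, via chromanol 6 (not isolated)
Conditions: DIBAL-H, CH2Cl2, −78 → 0 °C; then 2 M HCl–THF, rt
Reagents that add atoms: none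
Why: Hydride reduction of the aryl ketone in a non-nucleophilic medium should give the racemic benzylic carbinol, whose stereocentre is erased at once by acid-catalysed E1 dehydration through the cation stabilised by the ring oxygen and the para silyloxy group (the usual chromanone to 2H-chromene sequence).

Step 4
Reactants: 7 6-bromo-2,2-dimethyl-7-(triisopropylsilyloxy)-2H-chromene
Product: 8 2-[2,2-dimethyl-7-(triisopropylsilyloxy)-2H-chromen-6-yl]-4,4,5,5-tetramethyl-1,3,2-dioxaborolane
Conditions: B2pin2, Pd(dppf)Cl2 (5 mol%), KOAc, 1,4-dioxane, 90 °C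
Reagents that add atoms: bis(pinacolato)diboron, CC1(C)OB(OC1(C)C)B1OC(C)(C)C(C)(C)O1
Why: Miyaura borylation of an aryl bromide; halogen–lithium exchange is avoided because an ortho-lithiated aryl silyl ether would undergo O→C silyl migration.

Step 5
Reactants: 9 ethyl 2-acetyl-3-oxobutanoate
Product: 11 ethyl 2-methyl-4-oxo-4H-pyran-3-carboxylate, via enaminone 10 (not isolated)
Conditions: Me2NCH(OMe)2 (1.1 equiv), toluene, 80 °C; then AcOH, 80 °C
Reagents that add atoms: N,N-dimethylformamide dimethyl acetal, COC(OC)N(C)C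
Why: Aminomethylenation of an acetyl CH3 of the enolised 2-acyl-1,3-dicarbonyl, then acid-promoted addition–elimination by the enol oxygen, should close the γ-pyrone as it does with dehydroacetic acid and 2-acetylcyclohexane-1,3-diones; the two acetyl groups are equivalent, so no regiochemical question arises.

Step 6
Reactants: 11 ethyl 2-methyl-4-oxo-4H-pyran-3-carboxylate
Product: 12 ethyl 5-iodo-2-methyl-4-oxo-4H-pyran-3-carboxylate
Conditions: NIS (1.1 equiv), TFA (0.3 equiv), MeCN, 50 °C
Reagents that add atoms: N-iodosuccinimide, O=C1CCC(=O)N1I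
Why: Electrophilic α-iodination of the γ-pyrone at C5, its only unsubstituted enol-ether β-carbon (C6 is the electrophilic α-oxy carbon), as in the halogenation of 4-pyranones and chromones.

Step 7
Reactants: 8 2-[2,2-dimethyl-7-(triisopropylsilyloxy)-2H-chromen-6-yl]-4,4,5,5-tetramethyl-1,3,2-dioxaborolane; 12 ethyl 5-iodo-2-methyl-4-oxo-4H-pyran-3-carboxylate
Product: 13 ethyl 5-[2,2-dimethyl-7-(triisopropylsilyloxy)-2H-chromen-6-yl]-2-methyl-4-oxo-4H-pyran-3-carboxylate
Conditions: Pd(OAc)2 (5 mol%), SPhos (10 mol%), K3PO4, toluene–H2O (10:1), 60 °C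
Reagents that add atoms: none
Why: Suzuki–Miyaura coupling of an α-iodo enone with an aryl boronate, the pyranone counterpart of the 3-iodochromone route to isoflavones; SPhos should cope with the ortho-silyloxy boronate, and a weak base at moderate temperature spares the ester, the pyranone ring and the silyl ether.

Step 8
Reactants: 14 ethyl 5-oxohexanoate
Product: 16 6,6-dimethyltetrahydro-2H-pyran-2-one, via hydroxy ester 15 (not isolated)
Conditions: MeMgBr (1.05 equiv), THF, −78 → 0 °C; then 2 M HCl, rt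
Reagents that add atoms: methylmagnesium bromide, C[Mg]Br
Why: Grignard addition is chemoselective for the ketone over the ester at low temperature, and the tertiary alkoxide/alcohol lactonises readily (gem-dimethyl effect) with loss of ethanol.

Step 9
Reactants: 13 ethyl 5-[2,2-dimethyl-7-(triisopropylsilyloxy)-2H-chromen-6-yl]-2-methyl-4-oxo-4H-pyran-3-carboxylate; 16 6,6-dimethyltetrahydro-2H-pyran-2-one
Product: 18 3-[2,2-dimethyl-7-(triisopropylsilyloxy)-2H-chromen-6-yl]-5,7-dihydroxy-6-(3-hydroxy-3-methylbutyl)-4H-chromen-4-one, via keto alcohol 17 (not isolated)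
Conditions: LDA (1.1 equiv), THF, −78 °C (13 added to the base); 16 (1.3 equiv), −78 → −20 °C; LDA (2.5 equiv), −78 → 0 °C; AcOH, then aq NH4Cl
Reagents that add atoms: none
Why: Proposed new method: LDA removes a proton from the C2 methyl group of 13, which is vinylogous to both the C4 ketone and the ester, and the dienolate adds to the lactone carbonyl of 16; the lactolate opens and the expelled tertiary alkoxide takes the now doubly activated C8 proton, which forms C7–C8 and gives the enolate of 17. The second charge of LDA should give the alkoxide and the 1,3-dicarbonyl-type dianion, whose terminal carbanion (future C6) attacks the ring ester in a 6-(enolexo)-exo-trig Claisen closure (C5–C6); loss of ethoxide and enolisation of the 5,7-dione aromatise ring A. The closest known reactions are lateral lithiation, acylation and Dieckmann closure of ortho-toluate esters to naphthalene-1,3-diols, and the Claisen cyclisation of β-polyketone dianions. No stereocentre is formed, so no control element is needed. The step needs C6 to attack the ester carbon and nothing else: C8 would give a four-membered ring, the γ-pyrone carbonyl would give a bridged bicycle with a bridgehead double bond, and O-acylation through O7 is held back because the carbon terminus of the dianion is generated before the mixture is warmed. The 6-alkyl pattern is fixed by the substrate, since the chain sits on the lactone α-carbon between the two carbonyls that become C5–OH and C7–OH.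

Step 10
Reactants: 18 3-[2,2-dimethyl-7-(triisopropylsilyloxy)-2H-chromen-6-yl]-5,7-dihydroxy-6-(3-hydroxy-3-methylbutyl)-4H-chromen-4-one
Product: 19 5,7-dihydroxy-6-(3-hydroxy-3-methylbutyl)-3-(7-hydroxy-2,2-dimethyl-2H-chromen-6-yl)-4H-chromen-4-one
Conditions: TBAF (1.2 equiv), AcOH (1.5 equiv), THF, 0 °C
Reagents that add atoms: none
Why: Fluoride desilylation of the aryl silyl ether under buffered, non-acidic conditions, so the tertiary alcohol flanked by two phenols cannot cyclise to a dimethylchroman and the chromene is untouched.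

**Compound list**

1 | 4-bromobenzene-1,3-diol | Oc1ccc(Br)c(O)c1 | starting material
2 | 3-methylbut-2-enoic acid | CC(C)=CC(=O)O | starting material
3 | 1-(5-bromo-2,4-dihydroxyphenyl)-3-methylbut-2-en-1-one | CC(C)=CC(=O)c1cc(Br)c(O)cc1O | intermediate (not isolated)
4 | 6-bromo-7-hydroxy-2,2-dimethylchroman-4-one | CC1(C)CC(=O)c2cc(Br)c(O)cc2O1 | intermediate
5 | 6-bromo-2,2-dimethyl-7-(triisopropylsilyloxy)chroman-4-one | CC1(C)CC(=O)c2cc(Br)c(O[Si](C(C)C)(C(C)C)C(C)C)cc2O1 | intermediate
6 | rac-6-bromo-2,2-dimethyl-7-(triisopropylsilyloxy)chroman-4-ol | CC1(C)CC(O)c2cc(Br)c(O[Si](C(C)C)(C(C)C)C(C)C)cc2O1 | intermediate (not isolated)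
7 | 6-bromo-2,2-dimethyl-7-(triisopropylsilyloxy)-2H-chromene | CC1(C)C=Cc2cc(Br)c(O[Si](C(C)C)(C(C)C)C(C)C)cc2O1 | intermediate
8 | 2-[2,2-dimethyl-7-(triisopropylsilyloxy)-2H-chromen-6-yl]-4,4,5,5-tetramethyl-1,3,2-dioxaborolane | CC1(C)C=Cc2cc(B3OC(C)(C)C(C)(C)O3)c(O[Si](C(C)C)(C(C)C)C(C)C)cc2O1 | intermediate
9 | ethyl 2-acetyl-3-oxobutanoate | CCOC(=O)C(C(C)=O)C(C)=O | starting material
10 | ethyl (E)-2-acetyl-5-(dimethylamino)-3-oxopent-4-enoate | CCOC(=O)C(C(C)=O)C(=O)/C=C/N(C)C | intermediate (not isolated)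
11 | ethyl 2-methyl-4-oxo-4H-pyran-3-carboxylate | CCOC(=O)c1c(C)occc1=O | intermediate
12 | ethyl 5-iodo-2-methyl-4-oxo-4H-pyran-3-carboxylate | CCOC(=O)c1c(C)occ(I)c1=O | intermediate
13 | ethyl 5-[2,2-dimethyl-7-(triisopropylsilyloxy)-2H-chromen-6-yl]-2-methyl-4-oxo-4H-pyran-3-carboxylate | CCOC(=O)c1c(C)occ(-c2cc3C=CC(C)(C)Oc3cc2O[Si](C(C)C)(C(C)C)C(C)C)c1=O | intermediate (key-step precursor)
14 | ethyl 5-oxohexanoate | CCOC(=O)CCCC(C)=O | starting material
15 | ethyl 5-hydroxy-5-methylhexanoate (as its bromomagnesium alkoxide) | CCOC(=O)CCCC(C)(C)O | intermediate (not isolated)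
16 | 6,6-dimethyltetrahydro-2H-pyran-2-one | CC1(C)CCCC(=O)O1 | intermediate (key-step precursor)
17 | ethyl 5-[2,2-dimethyl-7-(triisopropylsilyloxy)-2H-chromen-6-yl]-2-(6-hydroxy-6-methyl-2-oxoheptyl)-4-oxo-4H-pyran-3-carboxylate | CCOC(=O)c1c(CC(=O)CCCC(C)(C)O)occ(-c2cc3C=CC(C)(C)Oc3cc2O[Si](C(C)C)(C(C)C)C(C)C)c1=O | intermediate (not isolated)
18 | 3-[2,2-dimethyl-7-(triisopropylsilyloxy)-2H-chromen-6-yl]-5,7-dihydroxy-6-(3-hydroxy-3-methylbutyl)-4H-chromen-4-one | CC(C)(O)CCc1c(O)cc2occ(-c3cc4C=CC(C)(C)Oc4cc3O[Si](C(C)C)(C(C)C)C(C)C)c(=O)c2c1O | intermediate (key-step product)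
19 | 5,7-dihydroxy-6-(3-hydroxy-3-methylbutyl)-3-(7-hydroxy-2,2-dimethyl-2H-chromen-6-yl)-4H-chromen-4-one | CC(C)(O)CCc1c(O)cc2occ(-c3cc4c(cc3O)OC(C)(C)C=C4)c(=O)c2c1O | target

**Step count**

Total steps: 10. Longest linear sequence: 7 steps (1, 2, 3, 4, 7, 9, 10).

**Steps most likely to fail**

1. Step 9 (new method). The stabilised dienolate may deprotonate the lactone instead of adding to it. The C7 enolate oxygen may acylate the ester (lactonisation to a fused 2-pyranone) before the dianion exists. The dienolate may also add in Michael fashion to C6 of unreacted pyranone.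
 Fallback (known chemistry only), from 8 back to 19: ring A is taken ready-made and the isoflavone is assembled by two cross-couplings.
 - 2,4,6-Trihydroxyacetophenone is silylated at its unchelated 4-hydroxyl (TIPSCl, imidazole) to 1-[2,6-dihydroxy-4-(triisopropylsilyloxy)phenyl]ethanone F1.
 - DMF-DMA gives (E)-3-(dimethylamino)-1-[2,6-dihydroxy-4-(triisopropylsilyloxy)phenyl]prop-2-en-1-one F2. Iodine/pyridine closes it to 5-hydroxy-3-iodo-7-(triisopropylsilyloxy)chromen-4-one F3; the two ortho hydroxyls are equivalent, so only one chromone can form.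
 - Benzyltrimethylammonium dichloroiodate/CaCO3 iodinates ortho to the chelated 5-hydroxyl to give 5-hydroxy-3,6-diiodo-7-(triisopropylsilyloxy)chromen-4-one F4.
 - Suzuki coupling with 8 at the more reactive C3–I gives 3-[2,2-dimethyl-7-(triisopropylsilyloxy)-2H-chromen-6-yl]-5-hydroxy-6-iodo-7-(triisopropylsilyloxy)chromen-4-one F5.
 - A B-alkyl Suzuki coupling with 9-(3-hydroxy-3-methylbutyl)-9-borabicyclo[3.3.1]nonane F6 (from 2-methylbut-3-en-2-ol and 9-BBN) puts the chain at C6 and gives the 7,2′-bis-O-TIPS ether of the target F7.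
 - TBAF/AcOH then gives 19. Here the 6-alkyl regiochemistry rests on the 5-OH-directed iodination instead of the benzannulation.

2. Step 7. Protodeboronation of the hindered, electron-rich boronate and hydroxide attack on the pyranone (ring opening at C2/C6, ester hydrolysis) may outrun transmetalation.
 Fallback, from 7 back to 13: the aryl group is installed before the pyranone exists, and the ring is built around an arylacetyl unit.
 - Pd-catalysed coupling of 7 with BrZnCH2CO2Et (Pd(dba)2/Q-Phos, THF) gives ethyl 2-[2,2-dimethyl-7-(triisopropylsilyloxy)-2H-chromen-6-yl]acetate F8.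
 - LiOH gives 2-[2,2-dimethyl-7-(triisopropylsilyloxy)-2H-chromen-6-yl]acetic acid F9.
 - 1-Chloro-N,N,2-trimethylprop-1-enylamine gives 2-[2,2-dimethyl-7-(triisopropylsilyloxy)-2H-chromen-6-yl]acetyl chloride F10.
 - F10 C-acylates the magnesium enolate of ethyl acetoacetate (MgCl2, pyridine) to ethyl 2-acetyl-4-[2,2-dimethyl-7-(triisopropylsilyloxy)-2H-chromen-6-yl]-3-oxobutanoate F11.
 - DMF-DMA condenses at the benzylic CH2 to ethyl 2-acetyl-5-(dimethylamino)-4-[2,2-dimethyl-7-(triisopropylsilyloxy)-2H-chromen-6-yl]-3-oxopent-4-enoate F12, and AcOH closes the pyranone to 13.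

3. Step 6. The ester-deactivated pyranone may iodinate slowly, with halogenation of the lateral methyl group or over-iodination competing.
 Fallback, from 10 back to 12: iodine is introduced during ring closure instead of afterwards. Enaminone 10 is isolated (step 5 without the AcOH stage) and treated with I2/pyridine in CHCl3 at rt. α-Iodination of the enaminone and closure by the enol oxygen (the 3-iodochromone protocol) should give 12 directly, bypassing 11. No new compound is made.

Further compounds
F1 | step 9 | 1-[2,6-dihydroxy-4-(triisopropylsilyloxy)phenyl]ethanone | CC(=O)c1c(O)cc(O[Si](C(C)C)(C(C)C)C(C)C)cc1O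
F2 | step 9 | (E)-3-(dimethylamino)-1-[2,6-dihydroxy-4-(triisopropylsilyloxy)phenyl]prop-2-en-1-one | CN(C)/C=C/C(=O)c1c(O)cc(O[Si](C(C)C)(C(C)C)C(C)C)cc1O
F3 | step 9 | 5-hydroxy-3-iodo-7-(triisopropylsilyloxy)chromen-4-one | O=c1c(I)coc2cc(O[Si](C(C)C)(C(C)C)C(C)C)cc(O)c12
F4 | step 9 | 5-hydroxy-3,6-diiodo-7-(triisopropylsilyloxy)chromen-4-one | O=c1c(I)coc2cc(O[Si](C(C)C)(C(C)C)C(C)C)c(I)c(O)c12
F5 | step 9 | 3-[2,2-dimethyl-7-(triisopropylsilyloxy)-2H-chromen-6-yl]-5-hydroxy-6-iodo-7-(triisopropylsilyloxy)chromen-4-one | O=c1c(-c3cc4C=CC(C)(C)Oc4cc3O[Si](C(C)C)(C(C)C)C(C)C)coc2cc(O[Si](C(C)C)(C(C)C)C(C)C)c(I)c(O)c12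
F6 | step 9 | 9-(3-hydroxy-3-methylbutyl)-9-borabicyclo[3.3.1]nonane | CC(C)(O)CCB1C2CCCC1CCC2
F7 | step 9 | 3-[2,2-dimethyl-7-(triisopropylsilyloxy)-2H-chromen-6-yl]-5-hydroxy-6-(3-hydroxy-3-methylbutyl)-7-(triisopropylsilyloxy)chromen-4-one | CC(C)(O)CCc1c(O[Si](C(C)C)(C(C)C)C(C)C)cc2occ(-c3cc4C=CC(C)(C)Oc4cc3O[Si](C(C)C)(C(C)C)C(C)C)c(=O)c2c1O
F8 | step 7 | ethyl 2-[2,2-dimethyl-7-(triisopropylsilyloxy)-2H-chromen-6-yl]acetate | CCOC(=O)Cc1cc2C=CC(C)(C)Oc2cc1O[Si](C(C)C)(C(C)C)C(C)C
F9 | step 7 | 2-[2,2-dimethyl-7-(triisopropylsilyloxy)-2H-chromen-6-yl]acetic acid | OC(=O)Cc1cc2C=CC(C)(C)Oc2cc1O[Si](C(C)C)(C(C)C)C(C)C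
F10 | step 7 | 2-[2,2-dimethyl-7-(triisopropylsilyloxy)-2H-chromen-6-yl]acetyl chloride | ClC(=O)Cc1cc2C=CC(C)(C)Oc2cc1O[Si](C(C)C)(C(C)C)C(C)C
F11 | step 7 | ethyl 2-acetyl-4-[2,2-dimethyl-7-(triisopropylsilyloxy)-2H-chromen-6-yl]-3-oxobutanoate | CCOC(=O)C(C(C)=O)C(=O)Cc1cc2C=CC(C)(C)Oc2cc1O[Si](C(C)C)(C(C)C)C(C)C
F12 | step 7 | ethyl 2-acetyl-5-(dimethylamino)-4-[2,2-dimethyl-7-(triisopropylsilyloxy)-2H-chromen-6-yl]-3-oxopent-4-enoate | CCOC(=O)C(C(C)=O)C(=O)C(=CN(C)C)c1cc2C=CC(C)(C)Oc2cc1O[Si](C(C)C)(C(C)C)C(C)C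
F0 | step 6 | none | none
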